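The data come from a simulation from invented constants; the scatter is artificial.

A closed, stirred vessel at constant volume holds substrate, partner, free catalyst and a little impurity, and product appears in it. Friday's flask is the one asked about; Monday's ran cooler.

| setting | Friday's | Monday's | flask |
|---|---|---|---|
| substrate | 10 mM | 10 mM | 10 mM |
| partner | 2 equiv | 2 equiv | 2.00 equiv |
| free catalyst | 10 mol% | 10 mol% | 10 mol% |
| impurity | 0.64 mM | 0.64 mM | 0.64 mM |
| temperature | 60 °C | 55 °C | 60 °C |
| remark | the very flask that is asked about, followed so far | run made earlier |  |
| time |  |  | 80 min |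

| Friday's: time / min | Friday's: product / % | Monday's: time / min | Monday's: product / % |
|---|---|---|---|
| 15.0 | 8.8 | 15.0 | 8.8 |
| 30.0 | 11.9 | 30.0 | 15.2 |
| 50.0 | 13.6 | 50.0 | 17.4 |
| 60.0 | 12.9 | 60.0 | 17.6 |
| 80.0 | 13.4 | 80.0 | 18.4 |

(standard deviation of a reading: 0.5 percentage points)

- ash: at 80 min add free catalyst, 50.0 % of the amount charged, then wait 80 min
- birch: at 80 min raise the temperature by 10 K, then wait 80 min
- oak: at 80 min add partner, 50.0 % of the amount charged, then wait 80 min
- cedar: at 80 min take out 90 % of the by-product then present, then wait 80 min
- elm: change nothing and wait 80 min more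

1. product, in percent of the substrate first charged, at 80 min
2. the remedy with the largest gain of product, or "none" below 2 percentage points (ash / birch / oak / cedar / elm / none)
3. product present, in percent of the substrate first charged, after ash
4. product present, in percent of the substrate first charged, after cedar

- the volume of additions can be left aside
- the numbers in the tables scatter with a standard deviation of 0.5 percentage points

The reckoning climbs from the fastest event to the slowest.

1. The rise. Friday's and Monday's flasks both read 8.8 % at 15.0 min. Held at that early pace, the last reading of Friday's flask takes 22.8 min by estimate, shorter than the 80 min of the look, and that of Monday's flask takes 31.4 min.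

2. The plateau. Friday's readings of 13.6 % and 13.4 % lie closer than the scatter of 0.5 points. So Friday's flask reads as stopped, and 13.4 % is the reckoned answer for now.

3. The stop. The last reading puts 1.34 mM of product in Friday's flask, and subtraction from the charge gives 8.66 mM of substrate, more than the product reading. The reckoning therefore reads the stop as a balance, which is thermodynamic control, and the higher ceiling of cooler Monday as a reaction giving off heat.

4. The carried quantity. The balance quotient, product times by-product over substrate times partner, with one by-product assumed per product, reads 0.0111 on Friday. With 1.84 mM of product, Monday's flask reads 0.0228. This pair of readings gives off a reckoned heat of 131 kJ mol⁻¹.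

5. The remedies. Ash leaves the quotient as it is, and birch lowers it. Oak gives about 1.66 mM of product. Cedar leaves 0.134 mM of by-product, and the first answer for the gain is 0.732 mM. Putting that back into substrate and partner gives 0.657 mM, so product reaches 20.0 %. In this reckoning cedar gains more than oak.

The forecast gives 13.4 % (13 % to 13.8 %) for now, ash as best, 16.5 % after ash (13.4 % to 20.5 %) and 13.5 % after cedar (13 % to 20.5 %). Its judgement runs: “An activated death seems likelier, though this is not certain.” It parts from the reckoning above on the best remedy, and its cedar figure is lower.

The flask gives 13.8 % at 80 min, 13.4 % after ash and 20.7 % after cedar; cedar brings the largest gain, 6.8 points.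

    substrate + free catalyst ⇌ catalyst intermediate A (K = 26.0 L mol⁻¹, k = 7.40 L mol⁻¹ s⁻¹, Ea = 45.0 kJ mol⁻¹, ΔH = −82.0 kJ mol⁻¹)
    partner + catalyst intermediate A ⇌ catalyst intermediate B (K = 9.90 L mol⁻¹, k = 4.40 L mol⁻¹ s⁻¹, Ea = 49.0 kJ mol⁻¹, ΔH = −28.0 kJ mol⁻¹)
    catalyst intermediate B ⇌ by-product + catalyst intermediate C (K = 0.00850 M, k = 0.120 s⁻¹, Ea = 83.0 kJ mol⁻¹, ΔH = 10.0 kJ mol⁻¹)
    catalyst intermediate C ⇌ free catalyst + product (K = 0.00580 M, k = 0.340 s⁻¹, Ea = 75.0 kJ mol⁻¹, ΔH = −32.0 kJ mol⁻¹)
    free catalyst + impurity → spent catalyst (k = 140 L mol⁻¹ s⁻¹, Ea = 56.0 kJ mol⁻¹)
    (constants at 60 °C)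

In this flask the step between catalyst intermediate C and free catalyst plus product relaxes with a half-life of 1.59 s, shorter than the 80 min of the look. The amounts in this flask at that time put the quotient at 0.0126, and at 800 min product still stands at 13.9 %. For a repeat at 85 °C, Friday's 0.0111 is reckoned down to 4.09 × 10⁻⁴. The first answer is 0.286 mM, and going round once more gives 0.280 mM, or 2.80 % of the substrate; that flask holds 2.78 % of product.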